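**Retrosynthetic overview**

1. Achilleol A 17 comes from ketone 16 (C1=O) by substrate-controlled hydride reduction in the last step.
2. Ketone 16 comes from the acyclic pentaenal 15 by carbene-catalysed intramolecular hydroacylation: the aldehyde carbon (C1) adds to the internal carbon of an isopropenyl group (C2). This closes the only ring, the cyclohexane, last, and turns =CH2 into the second methyl of the quaternary carbon.
3. Enabling feature: in the cyclohexane ring the quaternary C2 carries two methyl groups and lies between the carbinol carbon C1 and the tertiary C3–H. One methyl can therefore be written as the =CH2 of an isopropenyl group on C3, and C1 reaches C2 through C6–C5–C4–C3 (six-membered closure). C3 is not α to the carbonyl and keeps its configuration.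
4. Aldehyde 15 comes from the C25 allylic phosphate 10 and the C5 alkenylaluminium 12 by copper-catalysed enantioselective SN2' substitution, which sets C3 and both 1,1-disubstituted alkenes at once.
5. Phosphate 10 comes from geranyl phenyl sulfone (SeO2 oxidation of its (E)-methyl group) and (2E,6E)-farnesyl bromide by sulfone alkylation and desulfonylation.

Key step: step 11

Remark: ring atoms are numbered as in the cyclohexanol name of the target (C1 carbinol carbon, C2 CMe2, C3 CH bearing the chain, C4 C(=CH2), C5, C6); compounds 1, 5 and 11 are taken as purchasable; the sense of induction in step 8 is assumed to follow the established model for this catalyst class, and the ligand antipode that gives the (5S) product is the one to be used.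

**Route**

Step 1
Reactants: 1 geranyl bromide [(2E)-1-bromo-3,7-dimethylocta-2,6-diene]
Product: 2 geranyl phenyl sulfone
Conditions: PhSO2Na, DMF, rt
Reagents that add atoms: sodium benzenesulfinate, [Na+].[O-]S(=O)c1ccccc1
Why: SN2 S-alkylation of the sulfinate at the primary allylic bromide should give the sulfone without touching either alkene; no stereocentre is formed.

Step 2
Reactants: 2 geranyl phenyl sulfone
Product: 3 (2E,6E)-8-(benzenesulfonyl)-2,6-dimethylocta-2,6-dien-1-ol
Conditions: SeO2 (0.1 equiv), tBuOOH (2 equiv), salicylic acid (0.1 equiv), CH2Cl2, 0 °C to rt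
Reagents that add atoms: tert-butyl hydroperoxide, CC(C)(C)OO
Why: Riley allylic oxidation (ene reaction, then [2,3]-sigmatropic shift) should attack the electron-rich terminal trisubstituted alkene at its (E)-methyl group, the alkene next to the sulfone being deactivated; the (E) geometry of the new allylic alcohol follows from this known preference.

Step 3
Reactants: 3 (2E,6E)-8-(benzenesulfonyl)-2,6-dimethylocta-2,6-dien-1-ol
Product: 4 tert-butyldimethylsilyl ether of 3
Conditions: TBSCl, imidazole, CH2Cl2, rt
Reagents that add atoms: tert-butyldimethylsilyl chloride, CC(C)(C)[Si](C)(C)Cl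
Why: Standard silylation of the primary allylic alcohol protects it against the base of step 4 and the hydride of step 5.

Step 4
Reactants: 4 tert-butyldimethylsilyl ether of 3; 5 (2E,6E)-farnesyl bromide
Product: 7 C25 sulfone (silyl ether of (2E,6E,10E,14E)-8-(benzenesulfonyl)-2,6,11,15,19-pentamethylicosa-2,6,10,14,18-pentaen-1-ol; both epimers at C8), via α-lithio sulfone 6 (not isolated)
Conditions: n-BuLi, THF, −78 °C; then 5, −78 to −20 °C
Reagents that add atoms: n-butyllithium, [Li]CCCC (its lithium is found in 6 only)
Why: Alkylation of the sulfone-stabilised allylic carbanion with a primary allylic bromide (tail-to-tail prenyl coupling) forms the central C–C bond by SN2 at the carbon α to sulfur; the new sulfonyl-bearing centre is removed in step 5.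

Step 5
Reactants: 7 C25 sulfone
Product: 8 tert-butyldimethylsilyl ether of (2E,6E,10E,14E)-2,6,11,15,19-pentamethylicosa-2,6,10,14,18-pentaen-1-ol
Conditions: Pd(dppp)Cl2 (5 mol%), LiEt3BH (2.5 equiv), THF, 0 °C
Reagents that add atoms: none
Why: Palladium-catalysed hydride desulfonylation: the allylic sulfone ionises to a π-allylpalladium complex that should take hydride at the less substituted terminus, which keeps the (E)-trisubstituted alkene in place.

Step 6
Reactants: 8 silyl ether of the C25 alcohol
Product: 9 (2E,6E,10E,14E)-2,6,11,15,19-pentamethylicosa-2,6,10,14,18-pentaen-1-ol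
Conditions: TBAF, THF, 0 °C to rt
Reagents that add atoms: none
Why: Fluoride cleaves the silyl ether and leaves the pentaene untouched.

Step 7
Reactants: 9 C25 allylic alcohol
Product: 10 diethyl (2E,6E,10E,14E)-2,6,11,15,19-pentamethylicosa-2,6,10,14,18-pentaen-1-yl phosphate
Conditions: ClP(O)(OEt)2, Et3N, DMAP (cat.), CH2Cl2, 0 °C
Reagents that add atoms: diethyl chlorophosphate, CCOP(=O)(Cl)OCC
Why: Phosphorylation of the primary allylic alcohol installs the leaving group needed for copper-catalysed allylic substitution.

Step 8
Reactants: 10 C25 allylic phosphate; 11 tert-butyldimethyl(pent-4-yn-1-yloxy)silane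
Product: 13 tert-butyldimethylsilyl ether of (5S,8E,12E,16E)-8,13,17,21-tetramethyl-4-methylidene-5-(prop-1-en-2-yl)docosa-8,12,16,20-tetraen-1-ol, via alkenylaluminium 12 (not isolated)
Conditions: 11, DIBAL-H, Ni(dppp)Cl2 (3 mol%), THF, 22 °C; then 10, chiral sulfonate-bearing 4,5-diphenylimidazolinium salt (carbene precursor, 2.5 mol%) premixed with Ag2O, CuCl2·2H2O (5 mol%), THF, −15 °C
Reagents that add atoms: diisobutylaluminium hydride, CC(C)C[AlH]CC(C)C (its aluminium and isobutyl groups are found in 12 only)
Why: Nickel-catalysed α-selective hydroalumination places aluminium on the internal alkyne carbon, and the chiral carbene–copper catalyst should then transfer this alkenyl group in an enantioselective SN2' allylic substitution to the CH terminus of the (E)-allylic phosphate, so that one operation sets the C5 stereocentre of 13 (ring C3 of the target) under catalyst control and creates both 1,1-disubstituted alkenes.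

Step 9
Reactants: 13 silyl ether
Product: 14 (5S,8E,12E,16E)-8,13,17,21-tetramethyl-4-methylidene-5-(prop-1-en-2-yl)docosa-8,12,16,20-tetraen-1-ol
Conditions: TBAF, THF, 0 °C to rt
Reagents that add atoms: none
Why: Fluoride-mediated desilylation frees the primary alcohol; the bis-allylic stereocentre is not acidic enough to be affected.

Step 10
Reactants: 14 primary alcohol
Product: 15 (5S,8E,12E,16E)-8,13,17,21-tetramethyl-4-methylidene-5-(prop-1-en-2-yl)docosa-8,12,16,20-tetraenal
Conditions: PhI(OAc)2, TEMPO (10 mol%), CH2Cl2, rt
Reagents that add atoms: none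
Why: Oxoammonium-mediated oxidation is selective for the primary alcohol, stops at the aldehyde and does not touch the six alkenes.

Step 11
Reactants: 15 pentaenal
Product: 16 (3R)-2,2-dimethyl-4-methylidene-3-[(3E,7E,11E)-3,8,12,16-tetramethylheptadeca-3,7,11,15-tetraen-1-yl]cyclohexan-1-one
Conditions: 3-mesityl-5,6,7,8-tetrahydro-4H-cyclohepta[d]thiazol-3-ium perchlorate (20 mol%), DBU (18 mol%), 1,4-dioxane (0.02 M), 110 °C, argon
Reagents that add atoms: none
Why: Proposed new method: the thiazol-2-ylidene adds to the aldehyde carbon C1 and proton transfer gives the hydroxy-enamine (Breslow intermediate), an acyl-anion equivalent whose carbon C1 bonds to the internal isopropenyl carbon C2 while its O–H proton passes to the =CH2 terminus in one concerted, asynchronous five-centre transition state, after which the alkoxide expels the carbene and leaves the C1 ketone with =CH2 converted into the second methyl group of C2. The closest known reaction type is the carbene-catalysed intramolecular hydroacylation of unactivated 1,1-disubstituted alkenes by 2-allyloxy- and 2-allyl-benzaldehydes (chromanones and indanones with a quaternary α-carbon, described as Conia-ene-like), and what is new here is an enolisable aliphatic aldehyde on an all-carbon tether. The one ring closed is the cyclohexanone, in 6-exo-trig mode with respect to the isopropenyl C=C (bond C1–C2, the CH2 terminus stays outside the ring). No stereocentre is created, since C2 ends with two methyl groups, and the C3 centre set in step 8 is neither α to the new carbonyl nor involved, so it is carried through (its descriptor changes from S to R only because the priorities change). The step needs site selectivity among six C=C bonds and Markovnikov regiochemistry, and the substrate secures both because only the isopropenyl group can reach C1 through a six-membered ring with positive charge building up at a tertiary carbon (the 4-methylidene group would have to give a cyclobutanone, the chain alkenes are trisubstituted and remote). Aldol and acyloin self-condensation are to be held back by high dilution and by using less base than azolium salt.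

Step 12
Reactants: 16 ketone
Product: 17 achilleol A, (1S,3R)-2,2-dimethyl-4-methylidene-3-[(3E,7E,11E)-3,8,12,16-tetramethylheptadeca-3,7,11,15-tetraen-1-yl]cyclohexan-1-ol
Conditions: NaBH4, MeOH/THF, −20 °C
Reagents that add atoms: none
Why: Substrate-controlled hydride reduction: the small borohydride should attack along the axial trajectory on the face that carries the C3–H (anti to the chain), as in the reduction of 4,4-dimethyl-3-oxo triterpenoids to their equatorial alcohols, which sets C1 as (S) with the hydroxyl cis to the C3 chain.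

**Compound list**

1 | geranyl bromide, (2E)-1-bromo-3,7-dimethylocta-2,6-diene | CC(C)=CCC/C(C)=C/CBr | starting material
2 | geranyl phenyl sulfone | CC(C)=CCC/C(C)=C/CS(=O)(=O)c1ccccc1 | intermediate
3 | (2E,6E)-8-(benzenesulfonyl)-2,6-dimethylocta-2,6-dien-1-ol | OC/C(C)=C/CC/C(C)=C/CS(=O)(=O)c1ccccc1 | intermediate
4 | tert-butyldimethylsilyl ether of 3 | CC(C)(C)[Si](C)(C)OC/C(C)=C/CC/C(C)=C/CS(=O)(=O)c1ccccc1 | intermediate
5 | (2E,6E)-farnesyl bromide, (2E,6E)-1-bromo-3,7,11-trimethyldodeca-2,6,10-triene | BrC/C=C(\C)CC/C=C(\C)CCC=C(C)C | starting material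
6 | α-lithio sulfone from 4 (lithium on the sulfonyl-bearing carbon) | CC(C)(C)[Si](C)(C)OC/C(C)=C/CC/C(C)=C/C([Li])S(=O)(=O)c1ccccc1 | intermediate (not isolated)
7 | C25 sulfone, silyl ether of (2E,6E,10E,14E)-8-(benzenesulfonyl)-2,6,11,15,19-pentamethylicosa-2,6,10,14,18-pentaen-1-ol (both C8 epimers) | CC(C)(C)[Si](C)(C)OC/C(C)=C/CC/C(C)=C/C(C/C=C(\C)CC/C=C(\C)CCC=C(C)C)S(=O)(=O)c1ccccc1 | intermediate
8 | tert-butyldimethylsilyl ether of (2E,6E,10E,14E)-2,6,11,15,19-pentamethylicosa-2,6,10,14,18-pentaen-1-ol | CC(C)(C)[Si](C)(C)OC/C(C)=C/CC/C(C)=C/CC/C=C(\C)CC/C=C(\C)CCC=C(C)C | intermediate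
9 | (2E,6E,10E,14E)-2,6,11,15,19-pentamethylicosa-2,6,10,14,18-pentaen-1-ol | OC/C(C)=C/CC/C(C)=C/CC/C=C(\C)CC/C=C(\C)CCC=C(C)C | intermediate
10 | diethyl (2E,6E,10E,14E)-2,6,11,15,19-pentamethylicosa-2,6,10,14,18-pentaen-1-yl phosphate | CCOP(=O)(OCC)OC/C(C)=C/CC/C(C)=C/CC/C=C(\C)CC/C=C(\C)CCC=C(C)C | intermediate
11 | tert-butyldimethyl(pent-4-yn-1-yloxy)silane | C#CCCCO[Si](C)(C)C(C)(C)C | starting material
12 | diisobutyl[5-(tert-butyldimethylsilyloxy)pent-1-en-2-yl]aluminium | C=C(CCCO[Si](C)(C)C(C)(C)C)[Al](CC(C)C)CC(C)C | intermediate (not isolated)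
13 | tert-butyldimethylsilyl ether of (5S,8E,12E,16E)-8,13,17,21-tetramethyl-4-methylidene-5-(prop-1-en-2-yl)docosa-8,12,16,20-tetraen-1-ol | C=C(C)[C@@H](C(=C)CCCO[Si](C)(C)C(C)(C)C)CC/C(C)=C/CC/C=C(\C)CC/C=C(\C)CCC=C(C)C | intermediate
14 | (5S,8E,12E,16E)-8,13,17,21-tetramethyl-4-methylidene-5-(prop-1-en-2-yl)docosa-8,12,16,20-tetraen-1-ol | C=C(C)[C@@H](C(=C)CCCO)CC/C(C)=C/CC/C=C(\C)CC/C=C(\C)CCC=C(C)C | intermediate
15 | (5S,8E,12E,16E)-8,13,17,21-tetramethyl-4-methylidene-5-(prop-1-en-2-yl)docosa-8,12,16,20-tetraenal | C=C(C)[C@@H](C(=C)CCC=O)CC/C(C)=C/CC/C=C(\C)CC/C=C(\C)CCC=C(C)C | intermediate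
16 | (3R)-2,2-dimethyl-4-methylidene-3-[(3E,7E,11E)-3,8,12,16-tetramethylheptadeca-3,7,11,15-tetraen-1-yl]cyclohexan-1-one | C=C1CCC(=O)C(C)(C)[C@@H]1CC/C(C)=C/CC/C=C(\C)CC/C=C(\C)CCC=C(C)C | intermediate
17 | achilleol A, (1S,3R)-2,2-dimethyl-4-methylidene-3-[(3E,7E,11E)-3,8,12,16-tetramethylheptadeca-3,7,11,15-tetraen-1-yl]cyclohexan-1-ol | C=C1CC[C@H](O)C(C)(C)[C@@H]1CC/C(C)=C/CC/C=C(\C)CC/C=C(\C)CCC=C(C)C | target

**Step count and risks**

Total step count: 12. Longest linear sequence: 12 steps (1 to 17; 5 and 11 enter as purchased).

Most likely to fail: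

1. Step 11 (proposed new method). The acyl-anion intermediate may form but add to the alkene too slowly, so that aldol or acyloin self-condensation of the enolisable aldehyde consumes the material. The fallback uses known chemistry, still closes the ring through the same C1–C2 bond, sets out from 15 and comes back at 17. Aldehyde 15 would be condensed with hydroxylamine to the aldoxime F1. Slow oxidation with aqueous NaOCl in CH2Cl2 at high dilution would give the nitrile oxide F2 (not isolated), which undergoes intramolecular nitrile oxide cycloaddition onto the isopropenyl group to the cyclohexane-fused isoxazoline F3; the C2 epimers are of no consequence. Mo(CO)6 in wet acetonitrile would cleave the N–O bond and hydrolyse the imine to the β-hydroxy ketone F4. NaBH4 would give the 1,3-diol F5, TsCl in pyridine would sulfonylate the primary hydroxyl to the tosylate F6, and LiEt3BH would reduce the neopentyl tosylate (directly or through the oxetane) to the second methyl group, giving 17.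

2. Step 8. Alkenyl transfer may be slow on the β-methyl-substituted phosphate, with competing SN2 attack, isobutyl transfer or poor enantioface discrimination. The fallback sets out from 9 and comes back at 13. Sharpless asymmetric epoxidation of 9 (Ti(OiPr)4, D-(−)-diethyl tartrate, tBuOOH, 4 Å sieves, CH2Cl2, −20 °C) would give the (2R,3R)-epoxy alcohol F7. Opening at the CH carbon with inversion by the alkenylaluminium 12 (organoaluminium reagents open 2,3-epoxy alcohols at C3) would give the 1,2-diol F8. Thiocarbonyldiimidazole would convert it into the cyclic thiocarbonate F9, and Corey–Winter olefination with 1,3-dimethyl-2-phenyl-1,3,2-diazaphospholidine at 40 °C would regenerate the isopropenyl group, giving 13.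

3. Step 12. Facial selectivity of hydride delivery may be poor, because equatorial attack competes next to the gem-dimethyl carbon. The fallback sets out from 16 and comes back at 17: reagent-controlled Corey–Bakshi–Shibata reduction with (R)-2-methyl-CBS-oxazaborolidine and catecholborane in toluene at −78 °C, where the catalyst distinguishes the quaternary from the methylene flank of the ketone and should override substrate bias. No new compound is made.

**Further compounds**

F1 | step 11 | oxime of aldehyde 15 (either C=N geometry) | C=C(C)[C@@H](C(=C)CCC=NO)CC/C(C)=C/CC/C=C(\C)CC/C=C(\C)CCC=C(C)C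
F2 | step 11 | nitrile oxide from F1 (not isolated) | C=C(C)[C@@H](C(=C)CCC#[N+][O-])CC/C(C)=C/CC/C=C(\C)CC/C=C(\C)CCC=C(C)C
F3 | step 11 | 3a-methyl-5-methylidene-4-[(3E,7E,11E)-3,8,12,16-tetramethylheptadeca-3,7,11,15-tetraen-1-yl]-3,3a,4,5,6,7-hexahydro-2,1-benzoxazole (chain-bearing carbon as in 15, either epimer at C3a) | C=C1CCC2=NOCC2(C)[C@@H]1CC/C(C)=C/CC/C=C(\C)CC/C=C(\C)CCC=C(C)C
F4 | step 11 | 2-(hydroxymethyl)-2-methyl-4-methylidene-3-[(3E,7E,11E)-3,8,12,16-tetramethylheptadeca-3,7,11,15-tetraen-1-yl]cyclohexan-1-one (either epimer at C2) | C=C1CCC(=O)C(C)(CO)[C@@H]1CC/C(C)=C/CC/C=C(\C)CC/C=C(\C)CCC=C(C)C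
F5 | step 11 | 2-(hydroxymethyl)-2-methyl-4-methylidene-3-[(3E,7E,11E)-3,8,12,16-tetramethylheptadeca-3,7,11,15-tetraen-1-yl]cyclohexan-1-ol (hydroxyl cis to the chain, either epimer at C2) | C=C1CC[C@H](O)C(C)(CO)[C@@H]1CC/C(C)=C/CC/C=C(\C)CC/C=C(\C)CCC=C(C)C
F6 | step 11 | primary 4-methylbenzenesulfonate of F5 | C=C1CC[C@H](O)C(C)(COS(=O)(=O)c2ccc(C)cc2)[C@@H]1CC/C(C)=C/CC/C=C(\C)CC/C=C(\C)CCC=C(C)C
F7 | step 8 | [(2R,3R)-2-methyl-3-[(3E,7E,11E)-3,8,12,16-tetramethylheptadeca-3,7,11,15-tetraen-1-yl]oxiran-2-yl]methanol | OC[C@@]1(C)O[C@@H]1CC/C(C)=C/CC/C=C(\C)CC/C=C(\C)CCC=C(C)C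
F8 | step 8 | (2S,3R,6E,10E,14E)-3-[5-(tert-butyldimethylsilyloxy)pent-1-en-2-yl]-2,6,11,15,19-pentamethylicosa-6,10,14,18-tetraene-1,2-diol | OC[C@@](C)(O)[C@@H](C(=C)CCCO[Si](C)(C)C(C)(C)C)CC/C(C)=C/CC/C=C(\C)CC/C=C(\C)CCC=C(C)C
F9 | step 8 | cyclic thiocarbonate (1,3-dioxolane-2-thione) of diol F8 | C[C@@]1(COC(=S)O1)[C@@H](C(=C)CCCO[Si](C)(C)C(C)(C)C)CC/C(C)=C/CC/C=C(\C)CC/C=C(\C)CCC=C(C)C
F0 | step 12 | none | none
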